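**Retrosynthetic overview**
- Ring B is closed last at C2–C26 by an intramolecular palladium-catalysed allyl–alkenyl (Suzuki–Miyaura-type) coupling between a ring C allylic carbonate and a ring A tetrasubstituted alkenyl boronate.
- Ring C (C13=C14) comes from aldol cyclodehydration of a keto aldehyde; its C26 ketone comes from a Fukuyama coupling (C13–C26) of a ring A alkylzinc with a ring D thioester.
- Ring A fragment: 3-methylcyclopentenone plus (R)-4-bromo-3-methylbut-1-ene (B-alkyl Suzuki, C8–C9); CBS reduction and directed hydrogenation set C6 and C8; reductive enol triflation and borylation fix the C2=C3 geometry.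
- Ring D fragment: (R)-4-hydroxycyclopentenone to (S)-4-isopropyl-2-methylcyclopentenone; Mukaiyama–Michael addition and acetal alkylation set C24 and C15.
- Ring order: A and D (from cyclopentenones), then C, then B; the C17 and C26 carbinols are set together by one CBS reduction.

Assumption: atoms are labelled C1–C26 by their position in the given SMILES (O18 is the hydroxyl oxygen); β is the face of the C16 methyl and the hydroxyl group, α the face of H6, H8, H24 and H26.

**Route**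

Step 1
Reactants: 1 3-methylcyclopent-2-en-1-one
Product: 2 2-iodo-3-methylcyclopent-2-en-1-one
Conditions: I2, PhI(OCOCF3)2, pyridine, CH2Cl2, rt
Reagents that add atoms: iodine ([I][I])
Why: Johnson-type α-iodination of the enone (pyridine conjugate addition, iodination, elimination) gives the 2-iodoenone for cross-coupling, with no stereocenter formed.

Step 2
Reactants: 3 (E)-1,4-dibromobut-2-ene
Product: 4 (3R)-4-bromo-3-methylbut-1-ene
Conditions: MeMgBr, copper thiophene-2-carboxylate CuO2CC4H3S (3 mol%), chiral phosphoramidite ligand (enantiomer that gives the R product), CH2Cl2, −78 °C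
Reagents that add atoms: methylmagnesium bromide (C[Mg]Br)
Why: copper-catalysed asymmetric allylic alkylation (SN2' delivery of methyl) sets the methyl-bearing stereocenter that becomes C11 under ligand control, and the remaining non-allylic bromide is inert.

Step 3
Reactants: 2 2-iodo-3-methylcyclopent-2-en-1-one; 4 (3R)-4-bromo-3-methylbut-1-ene
Product: 6 2-[(3R)-4-bromo-3-methylbutyl]-3-methylcyclopent-2-en-1-one, via B-alkyl-9-BBN adduct 5 (not isolated)
Conditions: 9-BBN, THF, 0 °C to rt; then 2, PdCl2(dppf) (5 mol%), AsPh3, Cs2CO3, DMF/THF/H2O, rt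
Reagents that add atoms: none
Why: anti-Markovnikov hydroboration followed by B-alkyl Suzuki–Miyaura coupling with the α-iodoenone forms C8–C9, the primary alkyl bromide not undergoing oxidative addition under these conditions.

Step 4
Reactants: 6 2-[(3R)-4-bromo-3-methylbutyl]-3-methylcyclopent-2-en-1-one
Product: 7 (1S)-2-[(3R)-4-bromo-3-methylbutyl]-3-methylcyclopent-2-en-1-ol
Conditions: (R)-Me-CBS oxazaborolidine (0.2 equiv), BH3·SMe2, THF, −20 °C
Reagents that add atoms: none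
Why: Corey–Bakshi–Shibata reduction, with the α-substituted alkenyl carbon as the large group, delivers hydride to the β face and gives the (S)-allylic alcohol (OH α) under catalyst control.

Step 5
Reactants: 7 (1S)-2-[(3R)-4-bromo-3-methylbutyl]-3-methylcyclopent-2-en-1-ol
Product: 8 (1S,2S,3S)-2-[(3R)-4-bromo-3-methylbutyl]-3-methylcyclopentan-1-ol
Conditions: [Ir(cod)(PCy3)(py)]PF6 (5 mol%), H2 (10 bar), CH2Cl2, rt
Reagents that add atoms: none
Why: hydroxyl-directed hydrogenation delivers both hydrogens to the α face of the tetrasubstituted alkene, so the C8 chain and the C6 methyl end up cis to each other and trans to OH (C6 S, C8 S).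

Step 6
Reactants: 8 (1S,2S,3S)-2-[(3R)-4-bromo-3-methylbutyl]-3-methylcyclopentan-1-ol
Product: 9 (2S,3S)-2-[(3R)-4-bromo-3-methylbutyl]-3-methylcyclopentan-1-one
Conditions: Dess–Martin periodinane, NaHCO3, CH2Cl2, 0 °C
Reagents that add atoms: none
Why: Dess–Martin oxidation under buffered non-basic conditions gives the cis-2,3-disubstituted ketone without epimerising C8.

Step 7
Reactants: 9 (2S,3S)-2-[(3R)-4-bromo-3-methylbutyl]-3-methylcyclopentan-1-one
Product: 11 (4S,5S)-5-[(3R)-4-bromo-3-methylbutyl]-4-methylcyclopent-1-en-1-yl trifluoromethanesulfonate, via potassium enolate 10 (not isolated)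
Conditions: KN(SiMe3)2, THF, −78 °C; then PhNTf2, −78 to 0 °C
Reagents that add atoms: N-phenylbis(trifluoromethanesulfonimide) (FC(F)(F)S(=O)(=O)N(c1ccccc1)S(=O)(=O)C(F)(F)F)
Why: kinetic deprotonation at the unhindered C4 methylene and O-triflation give the less substituted enol triflate, so the C8 stereocenter is never enolised.

Step 8
Reactants: 11 (4S,5S)-5-[(3R)-4-bromo-3-methylbutyl]-4-methylcyclopent-1-en-1-yl trifluoromethanesulfonate
Product: 13 1-[(4S,5S)-5-[(3R)-4-bromo-3-methylbutyl]-4-methylcyclopent-1-en-1-yl]ethan-1-one, via ethoxydiene 12 (not isolated)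
Conditions: tributyl(1-ethoxyvinyl)stannane, Pd2(dba)3 (2.5 mol%), AsPh3, NMP, 40 °C; then 1 M HCl, rt
Reagents that add atoms: tributyl(1-ethoxyvinyl)stannane (C=C(OCC)[Sn](CCCC)(CCCC)CCCC); water (O)
Why: Stille coupling of the enol triflate with an acyl-anion equivalent and hydrolysis of the enol ether install the C2 acetyl group (C2 and the C1 methyl) as a conjugated enone in which C8 is no longer epimerisable.

Step 9
Reactants: 13 1-[(4S,5S)-5-[(3R)-4-bromo-3-methylbutyl]-4-methylcyclopent-1-en-1-yl]ethan-1-one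
Product: 15 (1Z)-1-[(2S,3S)-2-[(3R)-4-bromo-3-methylbutyl]-3-methylcyclopentylidene]ethyl trifluoromethanesulfonate, via lithium Z-enolate 14 (not isolated)
Conditions: LiBH(s-Bu)3, THF, −78 °C; then N-(5-chloropyridin-2-yl)triflimide (Comins' reagent), −78 to −20 °C
Reagents that add atoms: N-(5-chloropyridin-2-yl)-1,1,1-trifluoro-N-(trifluoromethylsulfonyl)methanesulfonamide (FC(F)(F)S(=O)(=O)N(c1ccc(Cl)cn1)S(=O)(=O)C(F)(F)F)
Why: conjugate hydride reduction of the s-trans enone (carbonyl oxygen syn to C8 to avoid allylic strain between the acetyl methyl and the C8 substituent) gives the Z-enolate, which is O-triflated with retention so that oxygen is cis to C8 and the methyl cis to C4.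

Step 10
Reactants: 15 (1Z)-1-[(2S,3S)-2-[(3R)-4-bromo-3-methylbutyl]-3-methylcyclopentylidene]ethyl trifluoromethanesulfonate
Product: 16 2-[(1E)-1-[(2S,3S)-2-[(3R)-4-bromo-3-methylbutyl]-3-methylcyclopentylidene]ethyl]-4,4,5,5-tetramethyl-1,3,2-dioxaborolane
Conditions: B2pin2, PdCl2(dppf) (5 mol%), KOAc, 1,4-dioxane, 80 °C
Reagents that add atoms: bis(pinacolato)diboron (CC1(C)OB(OC1(C)C)B1OC(C)(C)C(C)(C)O1)
Why: Miyaura borylation of the enol triflate proceeds with retention of alkene geometry (boron cis to C8; the descriptor changes only through CIP priorities) and leaves the alkyl bromide intact.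

Step 11
Reactants: 17 (4R)-4-hydroxycyclopent-2-en-1-one
Product: 18 (4R)-4-[(tert-butyldimethylsilyl)oxy]cyclopent-2-en-1-one
Conditions: TBSCl, imidazole, CH2Cl2, 0 °C
Reagents that add atoms: tert-butyldimethylsilyl chloride (CC(C)(C)[Si](C)(C)Cl)
Why: standard silylation protects the carbinol, which then serves as the stereodirecting leaving group.

Step 12
Reactants: 18 (4R)-4-[(tert-butyldimethylsilyl)oxy]cyclopent-2-en-1-one
Product: 20 (4S)-4-(propan-2-yl)cyclopent-2-en-1-one, via silyloxy ketone 19 (not isolated)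
Conditions: i-PrMgCl, CuBr·SMe2 (10 mol%), THF, −78 °C; NH4Cl (aq); then DBU, CH2Cl2, rt
Reagents that add atoms: isopropylmagnesium chloride (CC(C)[Mg]Cl)
Why: copper-catalysed conjugate addition occurs anti to the silyloxy group and E1cB loss of the silanol transposes the enone, so the isopropyl-bearing center (later C20, S) is set by the carbinol configuration.

Step 13
Reactants: 20 (4S)-4-(propan-2-yl)cyclopent-2-en-1-one
Product: 21 (4S)-2-iodo-4-(propan-2-yl)cyclopent-2-en-1-one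
Conditions: I2, pyridine, CH2Cl2, 0 °C to rt
Reagents that add atoms: iodine ([I][I])
Why: Johnson α-iodination of the β-unsubstituted enone is reliable and does not touch the γ stereocenter.

Step 14
Reactants: 21 (4S)-2-iodo-4-(propan-2-yl)cyclopent-2-en-1-one
Product: 22 (4S)-2-methyl-4-(propan-2-yl)cyclopent-2-en-1-one
Conditions: SnMe4, Pd2(dba)3 (2.5 mol%), AsPh3, CuI, NMP, 60 °C
Reagents that add atoms: tetramethylstannane (C[Sn](C)(C)C)
Why: Stille methylation of the α-iodoenone under neutral conditions installs the C16 methyl without racemising the γ center.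

Step 15
Reactants: 23 S-ethyl ethanethioate
Product: 25 {[1-(ethylsulfanyl)ethenyl]oxy}(trimethyl)silane, via lithium thioester enolate 24 (not isolated)
Conditions: LiN(i-Pr)2, THF, −78 °C; then Me3SiCl
Reagents that add atoms: chlorotrimethylsilane (C[Si](C)(C)Cl)
Why: enolisation and O-silylation give the ketene silyl thioacetal that serves as the acetate-enolate equivalent.

Step 16
Reactants: 22 (4S)-2-methyl-4-(propan-2-yl)cyclopent-2-en-1-one; 25 {[1-(ethylsulfanyl)ethenyl]oxy}(trimethyl)silane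
Product: 26 S-ethyl 2-[(1S,5S)-2-methyl-5-(propan-2-yl)-3-[(trimethylsilyl)oxy]cyclopent-2-en-1-yl]ethanethioate
Conditions: Ph3CSbCl6 (5 mol%), CH2Cl2, −78 °C
Reagents that add atoms: none
Why: Mukaiyama–Michael addition takes place anti to the C20 isopropyl group and sets C24 (S), with silyl transfer giving the regiodefined silyl enol ether.

Step 17
Reactants: 26 S-ethyl 2-[(1S,5S)-2-methyl-5-(propan-2-yl)-3-[(trimethylsilyl)oxy]cyclopent-2-en-1-yl]ethanethioate
Product: 27 S-ethyl 2-[(1S,2S,5S)-2-(dimethoxymethyl)-2-methyl-3-oxo-5-(propan-2-yl)cyclopentyl]ethanethioate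
Conditions: HC(OMe)3, Me3SiOTf (10 mol%), CH2Cl2, −78 to −40 °C
Reagents that add atoms: trimethyl orthoformate (COC(OC)OC)
Why: Mukaiyama-type alkylation of the silyl enol ether by the dimethoxycarbenium ion occurs trans to the adjacent C24 side chain and creates the quaternary C15 (S) carrying C14 as a masked aldehyde.

Step 18
Reactants: 16 2-[(1E)-1-[(2S,3S)-2-[(3R)-4-bromo-3-methylbutyl]-3-methylcyclopentylidene]ethyl]-4,4,5,5-tetramethyl-1,3,2-dioxaborolane; 27 S-ethyl 2-[(1S,2S,5S)-2-(dimethoxymethyl)-2-methyl-3-oxo-5-(propan-2-yl)cyclopentyl]ethanethioate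
Product: 29 (4R)-1-[(1S,2S,5S)-2-(dimethoxymethyl)-2-methyl-3-oxo-5-(propan-2-yl)cyclopentyl]-4-methyl-6-{(1S,2E,5S)-5-methyl-2-[1-(4,4,5,5-tetramethyl-1,3,2-dioxaborolan-2-yl)ethylidene]cyclopentyl}hexan-2-one, via alkylzinc bromide 28 (not isolated)
Conditions: Zn dust, LiCl, THF, 50 °C; then 27, PdCl2(PPh3)2 (5 mol%), toluene/THF, rt
Reagents that add atoms: none
Why: Fukuyama coupling of the alkylzinc with the thioester forms the C13–C26 ketone chemoselectively in the presence of the C17 ketone, the acetal and the alkenyl boronate (no base, so no B-to-Pd transfer).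

Step 19
Reactants: 29 (4R)-1-[(1S,2S,5S)-2-(dimethoxymethyl)-2-methyl-3-oxo-5-(propan-2-yl)cyclopentyl]-4-methyl-6-{(1S,2E,5S)-5-methyl-2-[1-(4,4,5,5-tetramethyl-1,3,2-dioxaborolan-2-yl)ethylidene]cyclopentyl}hexan-2-one
Product: 31 (3S,3aS,7aS)-7a-methyl-6-[(2R)-4-{(1S,2E,5S)-5-methyl-2-[1-(4,4,5,5-tetramethyl-1,3,2-dioxaborolan-2-yl)ethylidene]cyclopentyl}butan-2-yl]-3-(propan-2-yl)-2,3,3a,4-tetrahydro-1H-indene-1,5(7aH)-dione, via keto aldehyde 30 (not isolated)
Conditions: TsOH·H2O (cat.), acetone/H2O, rt; then piperidine/AcOH (cat.), toluene, 60 °C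
Reagents that add atoms: none
Why: acetal hydrolysis and intramolecular aldol condensation close ring C, because only attack of C13 on the non-enolisable C14 aldehyde gives a six-membered ring (attack from C25 would give a four-membered ring), which fixes the trans ring fusion already set at C15 and C24.

Step 20
Reactants: 31 (3S,3aS,7aS)-7a-methyl-6-[(2R)-4-{(1S,2E,5S)-5-methyl-2-[1-(4,4,5,5-tetramethyl-1,3,2-dioxaborolan-2-yl)ethylidene]cyclopentyl}butan-2-yl]-3-(propan-2-yl)-2,3,3a,4-tetrahydro-1H-indene-1,5(7aH)-dione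
Product: 32 (1R,3S,3aS,5R,7aS)-7a-methyl-6-[(2R)-4-{(1S,2E,5S)-5-methyl-2-[1-(4,4,5,5-tetramethyl-1,3,2-dioxaborolan-2-yl)ethylidene]cyclopentyl}butan-2-yl]-3-(propan-2-yl)-2,3,3a,4,5,7a-hexahydro-1H-indene-1,5-diol
Conditions: (S)-Me-CBS oxazaborolidine (0.3 equiv), BH3·SMe2 (2.2 equiv), THF, −20 °C
Reagents that add atoms: none
Why: Corey–Bakshi–Shibata reduction with one catalyst enantiomer delivers hydride to the β face of the C26 enone carbonyl, giving the axial α-alcohol (C26 R), and to the α face of the C17 ketone, matched with the bias away from the angular methyl, giving the β-alcohol (C17 R).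

Step 21
Reactants: 32 (1R,3S,3aS,5R,7aS)-7a-methyl-6-[(2R)-4-{(1S,2E,5S)-5-methyl-2-[1-(4,4,5,5-tetramethyl-1,3,2-dioxaborolan-2-yl)ethylidene]cyclopentyl}butan-2-yl]-3-(propan-2-yl)-2,3,3a,4,5,7a-hexahydro-1H-indene-1,5-diol
Product: 33 (1R,3S,3aS,5R,7aS)-1-hydroxy-7a-methyl-6-[(2R)-4-{(1S,2E,5S)-5-methyl-2-[1-(4,4,5,5-tetramethyl-1,3,2-dioxaborolan-2-yl)ethylidene]cyclopentyl}butan-2-yl]-3-(propan-2-yl)-2,3,3a,4,5,7a-hexahydro-1H-inden-5-yl methyl carbonate
Conditions: ClCO2Me, pyridine, DMAP (cat.), CH2Cl2, −20 °C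
Reagents that add atoms: methyl chloroformate (COC(=O)Cl)
Why: the unhindered allylic C26 alcohol is acylated selectively over the neopentylic C17 alcohol, which is flanked by the quaternary C15.

Step 22
Reactants: 33 (1R,3S,3aS,5R,7aS)-1-hydroxy-7a-methyl-6-[(2R)-4-{(1S,2E,5S)-5-methyl-2-[1-(4,4,5,5-tetramethyl-1,3,2-dioxaborolan-2-yl)ethylidene]cyclopentyl}butan-2-yl]-3-(propan-2-yl)-2,3,3a,4,5,7a-hexahydro-1H-inden-5-yl methyl carbonate
Product: 34 Aspergilol C
Conditions: Pd2(dba)3·CHCl3 (5 mol%), P(2-furyl)3 (20 mol%), THF, 50 °C, slow addition to 2 mM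
Reagents that add atoms: none
Why: Proposed new method: an intramolecular base-free Suzuki–Miyaura-type allyl–alkenyl coupling closes the eight-membered ring B, in which zerovalent palladium ionises the pseudo-axial α-carbonate with inversion and loss of CO2, the liberated methoxide activates the tethered pinacol boronate for boron-to-palladium transfer through a Pd–O–B bridge, and reductive elimination at the less hindered allyl terminus C26 (C14 is neopentylic) delivers C2 on the β face (net inversion, C26 S) with retention of the C2=C3 geometry and leaves C13=C14 in place; the closest known reactions are intermolecular palladium-catalysed couplings of allylic carbonates with aryl- and alkenylboron reagents (inversion) and palladium-catalysed allylic alkylation macrocyclisations, whereas ring closure by allyl–alkenylboron coupling with a tetrasubstituted alkenyl boronate has not been shown.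

**Compound list**
1 | 3-methylcyclopent-2-en-1-one | CC1=CC(=O)CC1 | starting material
2 | 2-iodo-3-methylcyclopent-2-en-1-one | CC1=C(I)C(=O)CC1 | intermediate
3 | (E)-1,4-dibromobut-2-ene | BrC/C=C/CBr | starting material
4 | (3R)-4-bromo-3-methylbut-1-ene | C=C[C@@H](C)CBr | intermediate
5 | 9-[(3R)-4-bromo-3-methylbutyl]-9-borabicyclo[3.3.1]nonane | C1CCC2CCCC1B2CC[C@@H](C)CBr | intermediate
6 | 2-[(3R)-4-bromo-3-methylbutyl]-3-methylcyclopent-2-en-1-one | O=C1CCC(C)=C1CC[C@@H](C)CBr | intermediate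
7 | (1S)-2-[(3R)-4-bromo-3-methylbutyl]-3-methylcyclopent-2-en-1-ol | O[C@H]1CCC(C)=C1CC[C@@H](C)CBr | intermediate
8 | (1S,2S,3S)-2-[(3R)-4-bromo-3-methylbutyl]-3-methylcyclopentan-1-ol | O[C@H]1CC[C@H](C)[C@@H]1CC[C@@H](C)CBr | intermediate
9 | (2S,3S)-2-[(3R)-4-bromo-3-methylbutyl]-3-methylcyclopentan-1-one | O=C1CC[C@H](C)[C@@H]1CC[C@@H](C)CBr | intermediate
10 | potassium (4S,5S)-5-[(3R)-4-bromo-3-methylbutyl]-4-methylcyclopent-1-en-1-olate | [K+].[O-]C1=CC[C@H](C)[C@@H]1CC[C@@H](C)CBr | intermediate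
11 | (4S,5S)-5-[(3R)-4-bromo-3-methylbutyl]-4-methylcyclopent-1-en-1-yl trifluoromethanesulfonate | O=S(=O)(OC1=CC[C@H](C)[C@@H]1CC[C@@H](C)CBr)C(F)(F)F | intermediate
12 | (4S,5S)-5-[(3R)-4-bromo-3-methylbutyl]-1-(1-ethoxyethenyl)-4-methylcyclopent-1-ene | C=C(OCC)C1=CC[C@H](C)[C@@H]1CC[C@@H](C)CBr | intermediate
13 | 1-[(4S,5S)-5-[(3R)-4-bromo-3-methylbutyl]-4-methylcyclopent-1-en-1-yl]ethan-1-one | CC(=O)C1=CC[C@H](C)[C@@H]1CC[C@@H](C)CBr | intermediate
14 | lithium (1Z)-1-[(2S,3S)-2-[(3R)-4-bromo-3-methylbutyl]-3-methylcyclopentylidene]ethan-1-olate | [Li+].C/C([O-])=C1\CC[C@H](C)[C@@H]1CC[C@@H](C)CBr | intermediate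
15 | (1Z)-1-[(2S,3S)-2-[(3R)-4-bromo-3-methylbutyl]-3-methylcyclopentylidene]ethyl trifluoromethanesulfonate | C/C(OS(=O)(=O)C(F)(F)F)=C1\CC[C@H](C)[C@@H]1CC[C@@H](C)CBr | intermediate
16 | 2-[(1E)-1-[(2S,3S)-2-[(3R)-4-bromo-3-methylbutyl]-3-methylcyclopentylidene]ethyl]-4,4,5,5-tetramethyl-1,3,2-dioxaborolane | C/C(B1OC(C)(C)C(C)(C)O1)=C1\CC[C@H](C)[C@@H]1CC[C@@H](C)CBr | intermediate
17 | (4R)-4-hydroxycyclopent-2-en-1-one | O=C1C=C[C@H](O)C1 | starting material
18 | (4R)-4-[(tert-butyldimethylsilyl)oxy]cyclopent-2-en-1-one | O=C1C=C[C@H](O[Si](C)(C)C(C)(C)C)C1 | intermediate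
19 | (3S,4R)-4-[(tert-butyldimethylsilyl)oxy]-3-(propan-2-yl)cyclopentan-1-one | O=C1C[C@@H](C(C)C)[C@H](O[Si](C)(C)C(C)(C)C)C1 | intermediate
20 | (4S)-4-(propan-2-yl)cyclopent-2-en-1-one | O=C1C[C@@H](C(C)C)C=C1 | intermediate
21 | (4S)-2-iodo-4-(propan-2-yl)cyclopent-2-en-1-one | O=C1C[C@@H](C(C)C)C=C1I | intermediate
22 | (4S)-2-methyl-4-(propan-2-yl)cyclopent-2-en-1-one | O=C1C[C@@H](C(C)C)C=C1C | intermediate
23 | S-ethyl ethanethioate | CC(=O)SCC | starting material
24 | lithium 1-(ethylsulfanyl)ethen-1-olate | [Li+].C=C([O-])SCC | intermediate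
25 | {[1-(ethylsulfanyl)ethenyl]oxy}(trimethyl)silane | C=C(SCC)O[Si](C)(C)C | intermediate
26 | S-ethyl 2-[(1S,5S)-2-methyl-5-(propan-2-yl)-3-[(trimethylsilyl)oxy]cyclopent-2-en-1-yl]ethanethioate | CC(C)[C@@H]1CC(O[Si](C)(C)C)=C(C)[C@H]1CC(=O)SCC | intermediate
27 | S-ethyl 2-[(1S,2S,5S)-2-(dimethoxymethyl)-2-methyl-3-oxo-5-(propan-2-yl)cyclopentyl]ethanethioate | COC(OC)[C@@]1(C)C(=O)C[C@@H](C(C)C)[C@@H]1CC(=O)SCC | intermediate
28 | bromo{(2R)-2-methyl-4-[(1S,2E,5S)-5-methyl-2-[1-(4,4,5,5-tetramethyl-1,3,2-dioxaborolan-2-yl)ethylidene]cyclopentyl]butyl}zinc | C/C(B1OC(C)(C)C(C)(C)O1)=C1\CC[C@H](C)[C@@H]1CC[C@@H](C)C[Zn]Br | intermediate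
29 | (4R)-1-[(1S,2S,5S)-2-(dimethoxymethyl)-2-methyl-3-oxo-5-(propan-2-yl)cyclopentyl]-4-methyl-6-{(1S,2E,5S)-5-methyl-2-[1-(4,4,5,5-tetramethyl-1,3,2-dioxaborolan-2-yl)ethylidene]cyclopentyl}hexan-2-one | C/C(B1OC(C)(C)C(C)(C)O1)=C1\CC[C@H](C)[C@@H]1CC[C@@H](C)CC(=O)C[C@H]1[C@H](C(C)C)CC(=O)[C@]1(C)C(OC)OC | intermediate
30 | (1S,2S,3S)-1-methyl-2-[(4R)-4-methyl-6-{(1S,2E,5S)-5-methyl-2-[1-(4,4,5,5-tetramethyl-1,3,2-dioxaborolan-2-yl)ethylidene]cyclopentyl}-2-oxohexyl]-5-oxo-3-(propan-2-yl)cyclopentane-1-carbaldehyde | C/C(B1OC(C)(C)C(C)(C)O1)=C1\CC[C@H](C)[C@@H]1CC[C@@H](C)CC(=O)C[C@H]1[C@H](C(C)C)CC(=O)[C@]1(C)C=O | intermediate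
31 | (3S,3aS,7aS)-7a-methyl-6-[(2R)-4-{(1S,2E,5S)-5-methyl-2-[1-(4,4,5,5-tetramethyl-1,3,2-dioxaborolan-2-yl)ethylidene]cyclopentyl}butan-2-yl]-3-(propan-2-yl)-2,3,3a,4-tetrahydro-1H-indene-1,5(7aH)-dione | C/C(B1OC(C)(C)C(C)(C)O1)=C1\CC[C@H](C)[C@@H]1CC[C@@H](C)C1=C[C@@]2(C)C(=O)C[C@@H](C(C)C)[C@@H]2CC1=O | intermediate
32 | (1R,3S,3aS,5R,7aS)-7a-methyl-6-[(2R)-4-{(1S,2E,5S)-5-methyl-2-[1-(4,4,5,5-tetramethyl-1,3,2-dioxaborolan-2-yl)ethylidene]cyclopentyl}butan-2-yl]-3-(propan-2-yl)-2,3,3a,4,5,7a-hexahydro-1H-indene-1,5-diol | C/C(B1OC(C)(C)C(C)(C)O1)=C1\CC[C@H](C)[C@@H]1CC[C@@H](C)C1=C[C@@]2(C)[C@H](O)C[C@@H](C(C)C)[C@@H]2C[C@H]1O | intermediate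
33 | (1R,3S,3aS,5R,7aS)-1-hydroxy-7a-methyl-6-[(2R)-4-{(1S,2E,5S)-5-methyl-2-[1-(4,4,5,5-tetramethyl-1,3,2-dioxaborolan-2-yl)ethylidene]cyclopentyl}butan-2-yl]-3-(propan-2-yl)-2,3,3a,4,5,7a-hexahydro-1H-inden-5-yl methyl carbonate | C/C(B1OC(C)(C)C(C)(C)O1)=C1\CC[C@H](C)[C@@H]1CC[C@@H](C)C1=C[C@@]2(C)[C@H](O)C[C@@H](C(C)C)[C@@H]2C[C@H]1OC(=O)OC | intermediate
34 | Aspergilol C | C/C1=C2\CC[C@H](C)[C@@H]2CC[C@@H](C)C2=C[C@@]3(C)[C@H](O)C[C@@H](C(C)C)[C@@H]3C[C@@H]21 | target

**Step count**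
Total step count: 22. Longest linear sequence: 14 steps (steps 1, 3 to 10 and 18 to 22).

**Steps most likely to fail**

Step 22 (proposed ring closure). Boron-to-palladium transfer from a tetrasubstituted alkenyl boronate may be too slow, and β-hydride loss from the allyl complex, protodeboronation or attack at C14 may compete. The fallback sets out from enone 31 and comes back at 34, and uses only known reaction types. Iododeboronation with N-iodosuccinimide (retention) gives (3S,3aS,7aS)-6-[(2R)-4-[(1S,2Z,5S)-2-(1-iodoethylidene)-5-methylcyclopentyl]butan-2-yl]-7a-methyl-3-(propan-2-yl)-2,3,3a,4-tetrahydro-1H-indene-1,5(7aH)-dione F6. Intramolecular Nozaki–Hiyama–Kishi 1,2-addition to the C26 enone carbonyl (CrCl2, catalytic NiCl2, DMSO/THF, high dilution) closes ring B as the 17-oxo-26-hydroxy tetracycle F7, a tertiary bis-allylic alcohol whose C26 configuration is immaterial. LiN(SiMe3)2 (1 equiv) then ClP(O)(OEt)2 gives its diethyl phosphate F8. Li/NH3 (THF, −78 °C, NH4Cl quench) cleaves the allylic C–O bond to a pentadienyl anion that is protonated at its central carbon C26 from the axial α face, which puts C2 equatorial as in the target. The same operation reduces the C17 ketone to the β-alcohol, so 34 is obtained directly.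

Step 9 (conjugate reduction and triflation). 1,2-Reduction may compete, and the enolate geometry rests on a conformational argument. The fallback sets out from ketone 9 and comes back at boronate 16. Ramirez olefination (CBr4, PPh3, CH2Cl2, 0 °C, non-basic) gives (2S,3S)-2-[(3R)-4-bromo-3-methylbutyl]-1-(dibromomethylidene)-3-methylcyclopentane F1. Site-selective Negishi monomethylation (MeZnCl, Pd(PPh3)4, THF) at the less hindered C–Br bond, the one cis to the C4 methylene, gives (2S,3S)-2-[(3R)-4-bromo-3-methylbutyl]-1-[(1Z)-1-bromoethylidene]-3-methylcyclopentane F2, with the remaining bromine cis to C8. Miyaura borylation (B2pin2, PdCl2(dppf), KOAc) converts F2 into 16 with retention.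

Step 19 (acetal hydrolysis and aldol cyclodehydration). The β-keto aldehyde 30 may deformylate, and acid may erode the alkenyl boronate. The fallback sets out from bromide 16 and thioester 27 and comes back at enone 31. Michaelis–Becker reaction of 16 with sodium dimethyl phosphite gives dimethyl {(2R)-2-methyl-4-[(1S,2E,5S)-5-methyl-2-[1-(4,4,5,5-tetramethyl-1,3,2-dioxaborolan-2-yl)ethylidene]cyclopentyl]butyl}phosphonate F3. Its lithio derivative (LiN(i-Pr)2, 2 equiv, −78 °C) is acylated by 27 to give the β-ketophosphonate acetal F4, phosphorylated at C13. Mild acetal hydrolysis gives the β-ketophosphonate aldehyde F5. Intramolecular Horner–Wadsworth–Emmons olefination under Masamune–Roush conditions (LiCl, DBU, MeCN) forms C13=C14 regiospecifically and closes ring C to 31 without exposing a free β-keto aldehyde to aldol conditions.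

**Further compounds**
F1 | step 9 | (2S,3S)-2-[(3R)-4-bromo-3-methylbutyl]-1-(dibromomethylidene)-3-methylcyclopentane | BrC(Br)=C1CC[C@H](C)[C@@H]1CC[C@@H](C)CBr
F2 | step 9 | (2S,3S)-2-[(3R)-4-bromo-3-methylbutyl]-1-[(1Z)-1-bromoethylidene]-3-methylcyclopentane | C/C(Br)=C1\CC[C@H](C)[C@@H]1CC[C@@H](C)CBr
F3 | step 19 | dimethyl {(2R)-2-methyl-4-[(1S,2E,5S)-5-methyl-2-[1-(4,4,5,5-tetramethyl-1,3,2-dioxaborolan-2-yl)ethylidene]cyclopentyl]butyl}phosphonate | C/C(B1OC(C)(C)C(C)(C)O1)=C1\CC[C@H](C)[C@@H]1CC[C@@H](C)CP(=O)(OC)OC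
F4 | step 19 | dimethyl {(4R)-1-[(1S,2S,5S)-2-(dimethoxymethyl)-2-methyl-3-oxo-5-(propan-2-yl)cyclopentyl]-4-methyl-6-{(1S,2E,5S)-5-methyl-2-[1-(4,4,5,5-tetramethyl-1,3,2-dioxaborolan-2-yl)ethylidene]cyclopentyl}-2-oxohexan-3-yl}phosphonate (epimers at C13) | C/C(B1OC(C)(C)C(C)(C)O1)=C1\CC[C@H](C)[C@@H]1CC[C@@H](C)C(P(=O)(OC)OC)C(=O)C[C@H]1[C@H](C(C)C)CC(=O)[C@]1(C)C(OC)OC
F5 | step 19 | dimethyl {(4R)-1-[(1S,2S,5S)-2-formyl-2-methyl-3-oxo-5-(propan-2-yl)cyclopentyl]-4-methyl-6-{(1S,2E,5S)-5-methyl-2-[1-(4,4,5,5-tetramethyl-1,3,2-dioxaborolan-2-yl)ethylidene]cyclopentyl}-2-oxohexan-3-yl}phosphonate (epimers at C13) | C/C(B1OC(C)(C)C(C)(C)O1)=C1\CC[C@H](C)[C@@H]1CC[C@@H](C)C(P(=O)(OC)OC)C(=O)C[C@H]1[C@H](C(C)C)CC(=O)[C@]1(C)C=O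
F6 | step 22 | (3S,3aS,7aS)-6-[(2R)-4-[(1S,2Z,5S)-2-(1-iodoethylidene)-5-methylcyclopentyl]butan-2-yl]-7a-methyl-3-(propan-2-yl)-2,3,3a,4-tetrahydro-1H-indene-1,5(7aH)-dione | C/C(I)=C1\CC[C@H](C)[C@@H]1CC[C@@H](C)C1=C[C@@]2(C)C(=O)C[C@@H](C(C)C)[C@@H]2CC1=O
F7 | step 22 | 17-oxo-26-hydroxy analogue of 34 (tertiary bis-allylic alcohol at C26, ketone at C17, C26 configuration undefined) | C/C1=C2\CC[C@H](C)[C@@H]2CC[C@@H](C)C2=C[C@@]3(C)C(=O)C[C@@H](C(C)C)[C@@H]3CC21O
F8 | step 22 | diethyl phosphate of F7 (phosphate on the C26 oxygen, ketone at C17) | C/C1=C2\CC[C@H](C)[C@@H]2CC[C@@H](C)C2=C[C@@]3(C)C(=O)C[C@@H](C(C)C)[C@@H]3CC21OP(=O)(OCC)OCC
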